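**Plan**

1. The central ring is labelled B1 (butyryl-bearing carbon), B2 and B6 (the C–OH carbons next to it), B3 and B5 (the carbons carrying the CH2 bridges) and B4 (the C–OH between the bridges). The last cuts remove five O-methyl groups and the B1–butyryl bond.
2. The key cut is B2–B3 and B5–B6. B3, B4 and B5 with the two bridge CH2 groups are a symmetric 1,5-disubstituted pentan-3-one, and B2, B1 and B6 are a malonyl unit, so the central benzene ring comes from the methyl enol ether of that ketone and malonyl dichloride.
3. The ketone is cut at both CH2–CH2(outer ring) bonds to divinyl ketone (from 1,5-dichloropentan-3-one) and two molecules of butyrylfilicinic acid, which comes from phloroglucinol by C-butyrylation and gem-dimethylation.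
4. Forward: the two outer rings are finished first (steps 1–2), joined to the five-carbon ketone chain (step 3) and capped as methyl enol ethers (step 4). The chain ketone is turned into its enol ether (steps 5–6), the central ring is closed last (step 7), then butyrylated (step 8) and unmasked (step 9).
5. Stereochemistry: the target has no stereocentre. The one stereogenic double bond on the way (the enol ether of step 6) is consumed in step 7.

Key step: step 7

**Remarks on the chemistry**

- Abbreviations: Fil = 5-butanoyl-2,4-dihydroxy-3,3-dimethyl-6-oxocyclohexa-1,4-dien-1-yl (the outer ring, drawn in the tautomer of the target SMILES); FilMe2 = its 2,4-di-O-methyl ether.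
- Assumption: the O-methylation of step 4 is drawn as giving the 2,4-di-O-methyl (cross-conjugated dienone) pattern on each outer ring; a regioisomeric enol ether would have the same skeleton, behave alike in steps 5–8 and converge in step 9.
- Assumption: the enol ether of step 6 is expected as an E/Z mixture, of which the Z isomer is drawn; both isomers give the same product in step 7.

**Route**

Step 1
Reactants: 1 phloroglucinol; 2 butyryl chloride
Product: 3 1-(2,4,6-trihydroxyphenyl)butan-1-one
Conditions: AlCl3, PhNO2/CH2Cl2, 0 °C → 40 °C; aq. HCl
Reagents that add atoms: none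
Why: Friedel–Crafts acylation of the highly activated triol, in which the first acyl group deactivates the ring so that mono-acylation should be clean; no stereocentre arises.

Step 2
Reactants: 3 1-(2,4,6-trihydroxyphenyl)butan-1-one
Product: 4 2-butanoyl-3,5-dihydroxy-4,4-dimethylcyclohexa-2,5-dien-1-one (butyrylfilicinic acid)
Conditions: NaOMe (3 equiv), MeI (2.2 equiv), MeOH, 0 °C → rt; aq. HCl
Reagents that add atoms: iodomethane, CI
Why: Dearomatising C-methylation of the acylphloroglucinolate (the classical route to acylfilicinic acids), in which the second methyl group enters at the carbon already methylated and the resulting vinylogous acid anion is a much weaker nucleophile, which limits further methylation; the new quaternary carbon carries two identical groups and is not a stereocentre.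

Step 3
Reactants: 4 butyrylfilicinic acid (2.3 equiv); 5 1,5-dichloropentan-3-one
Product: 8 1,5-bis(Fil)pentan-3-one, via penta-1,4-dien-3-one 6 (not isolated), via mono-adduct vinyl ketone 7 (not isolated)
Conditions: Et3N (5 equiv), MeCN, 0 °C, 5 added slowly to 4, then rt; work-up at pH 4
Reagents that add atoms: none
Why: E1cB loss of HCl from the β-chloro ketone releases the vinyl ketone at low concentration and the ammonium enolate of 4 adds through its only unsubstituted ring carbon (Michael addition), once on each vinyl group, while excess 4 and slow addition of 5 favour the 2:1 adduct over a second, intramolecular addition at the already substituted carbon; no stereocentre is formed.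

Step 4
Reactants: 8 1,5-bis(Fil)pentan-3-one
Product: 9 1,5-bis(FilMe2)pentan-3-one
Conditions: TMSCHN2 (excess), MeOH/toluene, 0 °C → rt
Reagents that add atoms: (trimethylsilyl)diazomethane, C[Si](C)(C)C=[N+]=[N-]
Why: O-Methylation of acidic enols by a diazoalkane (proton transfer, then collapse of the methyldiazonium–enolate ion pair on oxygen) should cap the vinylogous acid OH and the chelated enol OH of each ring without C-alkylation, which removes every acidic hydrogen before the acid chloride chemistry.

Step 5
Reactants: 9 1,5-bis(FilMe2)pentan-3-one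
Product: 10 3,3-dimethoxy-1,5-bis(FilMe2)pentane
Conditions: HC(OMe)3, p-TsOH (cat.), MeOH, rt; Et3N quench
Reagents that add atoms: trimethyl orthoformate, COC(OC)OC; methanol, CO
Why: Acid-catalysed ketalisation with orthoformate as water scavenger should touch only the saturated, unhindered dialkyl ketone, because the butyryl and ring carbonyls are vinylogous ester carbonyls on fully substituted carbons and any methoxy exchange at the ring enol ethers in methanol is degenerate.

Step 6
Reactants: 10 3,3-dimethoxy-1,5-bis(FilMe2)pentane
Product: 11 (2Z)-3-methoxy-1,5-bis(FilMe2)pent-2-ene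
Conditions: TMSOTf (1.5 equiv), iPr2NEt (2 equiv), CH2Cl2, −20 °C → 0 °C
Reagents that add atoms: none
Why: Ketal-to-enol-ether elimination, in which TMSOTf ionises the ketal to a methoxycarbenium ion far faster than it silylates a ketone at this temperature and the hindered amine removes an α-proton, so that the enol ether is placed only at the former dialkyl ketone; the ketal is symmetric, so one constitutional isomer results.

Step 7
Reactants: 11 (2Z)-3-methoxy-1,5-bis(FilMe2)pent-2-ene; 12 malonyl dichloride
Product: 14 5-methoxy-4,6-bis[(FilMe2)methyl]benzene-1,3-diol, via methoxy enone acid chloride 13 (not isolated)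
Conditions: 12 (1.05 equiv), Et2O/CH2Cl2, 0.02 M, −20 °C → rt; aq. NaHCO3
Reagents that add atoms: none
Why: Proposed new method: the enol ether carbon B3 attacks one acid chloride and the methoxycarbenium ion loses a proton to give the β-methoxy enone acid chloride 13, as in the known acylation of alkyl enol ethers by reactive acid chlorides; under the HCl set free, 13 equilibrates with its cross-conjugated enol ether tautomer, whose carbon B5 attacks the second acid chloride and forms B5–B6, and loss of a proton and enolisation of the 5-methoxycyclohexene-1,3-dione give the aromatic ring. The closest known reaction is the Effenberger cyclisation of cyclic ketone methyl or silyl enol ethers with malonyl dichloride to bicyclo[3.3.1]nonane-2,4,9-triones, which has not been shown to give a benzene ring from an open-chain ketone. The central ring closes in a 6-(enolendo)-exo-trig mode at the acyl carbon B6; no stereocentre is formed and the geometry of 11 is erased. The step needs closure at carbon and not at oxygen, since open-chain silyl enol ethers normally end as 4-hydroxy-2-pyranones: the methyl group of 11 stays on the B4 oxygen through the first acylation and blocks lactonisation, so B5 is the only nucleophile that can reach the second acid chloride through a six-membered transition state. The symmetry of the ketone makes it immaterial which α-carbon reacts first, the outer rings offer neither a free OH nor an unsubstituted nucleophilic carbon, and high dilution disfavours intermolecular acylation.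

Step 8
Reactants: 14 5-methoxy-4,6-bis[(FilMe2)methyl]benzene-1,3-diol; 2 butyryl chloride
Product: 15 1-[2,6-dihydroxy-4-methoxy-3,5-bis[(FilMe2)methyl]phenyl]butan-1-one
Conditions: AlCl3 (excess), CH2Cl2/PhNO2, −10 °C → 0 °C; aq. HCl
Reagents that add atoms: none
Why: Friedel–Crafts acylation at the only free aromatic CH, which lies ortho to two OH groups and para to the OMe group, while the outer rings have no unsubstituted nucleophilic carbon and the product is held as an aluminium chelate that resists further reaction.

Step 9
Reactants: 15 1-[2,6-dihydroxy-4-methoxy-3,5-bis[(FilMe2)methyl]phenyl]butan-1-one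
Product: 16 1-[2,4,6-trihydroxy-3,5-bis[(Fil)methyl]phenyl]butan-1-one (target)
Conditions: BBr3 (excess), CH2Cl2, −78 °C → 0 °C; then H2O/THF
Reagents that add atoms: none
Why: Lewis acid-mediated SN2 demethylation, in which BBr3 binds each ether or vinylogous ester oxygen and bromide removes the methyl group (the four vinylogous esters leave as stabilised boron enolates, the di-ortho-substituted anisole is twisted and basic), run cold and acidic to avoid the base-induced exchange of methylene bridges, with aqueous work-up releasing the five OH groups.

**Compound list**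

1 | phloroglucinol | Oc1cc(O)cc(O)c1 | starting material
2 | butyryl chloride | CCCC(=O)Cl | starting material
3 | 1-(2,4,6-trihydroxyphenyl)butan-1-one | CCCC(=O)c1c(O)cc(O)cc1O | intermediate
4 | 2-butanoyl-3,5-dihydroxy-4,4-dimethylcyclohexa-2,5-dien-1-one (butyrylfilicinic acid) | CCCC(=O)C1=C(O)C(C)(C)C(O)=CC1=O | intermediate
5 | 1,5-dichloropentan-3-one | ClCCC(=O)CCCl | starting material
6 | penta-1,4-dien-3-one (not isolated) | C=CC(=O)C=C | intermediate
7 | 1-(Fil)pent-4-en-3-one, mono-adduct vinyl ketone (not isolated) | CCCC(=O)C1=C(O)C(C)(C)C(O)=C(CCC(=O)C=C)C1=O | intermediate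
8 | 1,5-bis(Fil)pentan-3-one | CCCC(=O)C1=C(O)C(C)(C)C(O)=C(CCC(=O)CCC2=C(O)C(C)(C)C(O)=C(C(=O)CCC)C2=O)C1=O | intermediate
9 | 1,5-bis(FilMe2)pentan-3-one | CCCC(=O)C1=C(OC)C(C)(C)C(OC)=C(CCC(=O)CCC2=C(OC)C(C)(C)C(OC)=C(C(=O)CCC)C2=O)C1=O | intermediate
10 | 3,3-dimethoxy-1,5-bis(FilMe2)pentane | CCCC(=O)C1=C(OC)C(C)(C)C(OC)=C(CCC(OC)(OC)CCC2=C(OC)C(C)(C)C(OC)=C(C(=O)CCC)C2=O)C1=O | intermediate
11 | (2Z)-3-methoxy-1,5-bis(FilMe2)pent-2-ene (Z isomer drawn, E/Z mixture expected) | CCCC(=O)C1=C(OC)C(C)(C)C(OC)=C(C/C=C(\OC)CCC2=C(OC)C(C)(C)C(OC)=C(C(=O)CCC)C2=O)C1=O | intermediate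
12 | malonyl dichloride | O=C(Cl)CC(=O)Cl | starting material
13 | (4E)-5-methoxy-3-oxo-7-(FilMe2)-4-[(FilMe2)methyl]hept-4-enoyl chloride (not isolated; E isomer drawn, push–pull double bond) | CCCC(=O)C1=C(OC)C(C)(C)C(OC)=C(C/C(C(=O)CC(Cl)=O)=C(\OC)CCC2=C(OC)C(C)(C)C(OC)=C(C(=O)CCC)C2=O)C1=O | intermediate
14 | 5-methoxy-4,6-bis[(FilMe2)methyl]benzene-1,3-diol | CCCC(=O)C1=C(OC)C(C)(C)C(OC)=C(Cc2c(O)cc(O)c(CC3=C(OC)C(C)(C)C(OC)=C(C(=O)CCC)C3=O)c2OC)C1=O | intermediate
15 | 1-[2,6-dihydroxy-4-methoxy-3,5-bis[(FilMe2)methyl]phenyl]butan-1-one | CCCC(=O)C1=C(OC)C(C)(C)C(OC)=C(Cc2c(O)c(C(=O)CCC)c(O)c(CC3=C(OC)C(C)(C)C(OC)=C(C(=O)CCC)C3=O)c2OC)C1=O | intermediate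
16 | 1-[2,4,6-trihydroxy-3,5-bis[(Fil)methyl]phenyl]butan-1-one (CNP0287270.0) | CCCC(=O)C1=C(O)C(C)(C)C(O)=C(Cc2c(O)c(CC3=C(O)C(C)(C)C(O)=C(C(=O)CCC)C3=O)c(O)c(C(=O)CCC)c2O)C1=O | target

**Step count**

Total: 9 steps. Longest linear sequence: 9 steps (phloroglucinol 1 to target 16).

**Steps most likely to fail**

Step 7 (Proposed new method). The second acylation may not close at B5: the chain may stall at the mono-acylated stage, react intermolecularly to oligomers, or lose its enol ether to the HCl set free. The outer-ring vinylogous ester oxygens may also be acylated and then demethylated by chloride.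
Fallback, from 9, returning at 16: the ring is built through its oxygen-closed isomer with known reactions. Ketone 9 is silylated (TMSOTf, Et3N, CH2Cl2, −78 °C, one equivalent) to the (Z)-trimethylsilyl enol ether F1. With malonyl dichloride 12 this should give, as open-chain silyl enol ethers normally do, the 5,6-disubstituted 4-hydroxy-2-pyranone F2. Mg(OMe)2 in methanol opens the lactone to the methyl 3,5-dioxo ester F3, and NaOMe in hot methanol effects Claisen cyclisation of the B5 carbanion onto the ester to give the 2,4-disubstituted phloroglucinol F4 with a free OH at B4. F4 is butyrylated under the conditions of step 8 to the acylphloroglucinol F5, and BBr3 as in step 9 removes its four methyl groups, so the sequence rejoins the route at the target 16.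

Step 3. The mono-adduct 7 may add a second time through its already substituted ring carbon (intramolecular spiro-annulation to a quaternary centre) faster than a second molecule of 4 adds. The free enol OH groups of 8 may also close onto the chain ketone (hemiketal, then spiroketal) during acidic handling.
Fallback, from 4, returning at 8: the polarity of bridge formation is reversed so that no enone is ever present. Compound 4 is converted with aqueous formaldehyde and dimethylamine in ethanol into the Mannich base F6. Two equivalents of F6 are then warmed with 3-oxopentanedioic acid in buffered aqueous dioxane. Loss of dimethylamine, conjugate addition of the β-keto acid at each of its two α-carbons and loss of two molecules of CO2 should deliver 8.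

Step 8. The acylium ion or AlCl3 may attack B3 or B5 in an ipso sense and split off an outer ring (cleavage or exchange of the methylene bridges), and methyl ethers may be lost unevenly under the Lewis acid.
Fallback, from 14, returning at 16: the order of the last two operations is inverted. Compound 14 is first demethylated with BBr3 (CH2Cl2, −78 °C → 0 °C) to the free bis(Fil-methyl)phloroglucinol F7, whose only carbon nucleophile is the aromatic CH. F7 is then acylated with butyric acid in BF3·OEt2 at 60 °C (chelate-directed C-acylation), and hydrolysis of the boron chelates gives the target 16 directly.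

**Further compounds**

F1 | step 7 | (2Z)-3-(trimethylsilyloxy)-1,5-bis(FilMe2)pent-2-ene | CCCC(=O)C1=C(OC)C(C)(C)C(OC)=C(C/C=C(\O[Si](C)(C)C)CCC2=C(OC)C(C)(C)C(OC)=C(C(=O)CCC)C2=O)C1=O
F2 | step 7 | 4-hydroxy-6-[2-(FilMe2)ethyl]-5-[(FilMe2)methyl]-2H-pyran-2-one | CCCC(=O)C1=C(OC)C(C)(C)C(OC)=C(CC2=C(CCC3=C(OC)C(C)(C)C(OC)=C(C(=O)CCC)C3=O)OC(=O)C=C2O)C1=O
F3 | step 7 | methyl 3,5-dioxo-7-(FilMe2)-4-[(FilMe2)methyl]heptanoate (racemic, configurationally labile at C4) | CCCC(=O)C1=C(OC)C(C)(C)C(OC)=C(CC(C(=O)CC(=O)OC)C(=O)CCC2=C(OC)C(C)(C)C(OC)=C(C(=O)CCC)C2=O)C1=O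
F4 | step 7 | 2,4-bis[(FilMe2)methyl]benzene-1,3,5-triol | CCCC(=O)C1=C(OC)C(C)(C)C(OC)=C(Cc2c(O)cc(O)c(CC3=C(OC)C(C)(C)C(OC)=C(C(=O)CCC)C3=O)c2O)C1=O
F5 | step 7 | 1-[2,4,6-trihydroxy-3,5-bis[(FilMe2)methyl]phenyl]butan-1-one | CCCC(=O)C1=C(OC)C(C)(C)C(OC)=C(Cc2c(O)c(C(=O)CCC)c(O)c(CC3=C(OC)C(C)(C)C(OC)=C(C(=O)CCC)C3=O)c2O)C1=O
F6 | step 3 | 2-butanoyl-6-[(dimethylamino)methyl]-3,5-dihydroxy-4,4-dimethylcyclohexa-2,5-dien-1-one | CCCC(=O)C1=C(O)C(C)(C)C(O)=C(CN(C)C)C1=O
F7 | step 8 | 2,4-bis[(Fil)methyl]benzene-1,3,5-triol | CCCC(=O)C1=C(O)C(C)(C)C(O)=C(Cc2c(O)cc(O)c(CC3=C(O)C(C)(C)C(O)=C(C(=O)CCC)C3=O)c2O)C1=O
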